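**Plan**
- Retrosynthesis: the 7-O acetal and the 8-O-methyl group are handled last; the pyranone is cut at O1–C8a to an open 1,3-diketone; the diketone is cut at C3–C4 (aldol, then oxidation), the B-ring ketone at C2–C1′ (aryllithium plus Weinreb amide), and the prenyl ether at O–CH2.
- Forward: a B-ring α-methoxy ketone (2 steps) and a MOM/bis-silyl-protected 2,4,5-trihydroxybenzaldehyde (2 steps) are joined by aldol addition, oxidised to the diketone and desilylated to the hydroquinone. Ring C is the only ring built and closes in step 8; selective 8-O-methylation and MOM removal finish the route.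
- Enabling feature: O1 sits on C8a, the ring-A carbon ortho to C4a (which carries the C4 acyl carbon), and the oxygens on C5 and C8 are para to each other. Ring A is therefore a hydroquinone whose quinone is a 2-acyl-1,4-benzoquinone with its most electrophilic carbon at C8a, so O1 can arrive as the enol oxygen of the diketone.
- Stereochemistry: the target has no stereocentre and no stereogenic double bond. The two aldol stereocentres are transient and are erased by oxidation and aromatisation.

Key step: step 8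

Remark: the target is achiral, so no enantiomer has to be selected; the aldol adduct is carried as a mixture of racemic diastereomers.
Assumption: in step 10 the chelated 5-hydroxyl is taken to be silylated together with O-7, so the unisolated intermediate is written as the 5,7-bis(trimethylsilyl) ether; if it stays free, the outcome after the aqueous quench is the same.
Assumption: n-BuLi, LDA and TBAF are used as commercial solutions.

**Route**

Step 1
Reactants: 1 4-bromo-2-methoxyphenol; 2 prenyl bromide (1-bromo-3-methylbut-2-ene)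
Product: 3 4-bromo-2-methoxy-1-(3-methylbut-2-enyloxy)benzene
Conditions: K2CO3, DMF, rt
Reagents that add atoms: none
Why: Williamson ether synthesis; the phenoxide displaces the primary allylic bromide by SN2, and carbonate at room temperature is too mild for C-alkylation or SN2′ to compete.

Step 2
Reactants: 3 4-bromo-2-methoxy-1-(3-methylbut-2-enyloxy)benzene; 4 N,2-dimethoxy-N-methylacetamide
Product: 7 2-methoxy-1-[3-methoxy-4-(3-methylbut-2-enyloxy)phenyl]ethan-1-one, via aryllithium 5 (not isolated), via lithium hemiaminal adduct 6 (not isolated)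
Conditions: n-BuLi, THF, −78 °C; then 4, −78 → −20 °C; aq. NH4Cl
Reagents that add atoms: none
Why: Weinreb ketone synthesis; bromine–lithium exchange at −78 °C is faster than deprotonation of the allylic ether, and the aryllithium adds only once because the chelated tetrahedral adduct persists until the quench.

Step 3
Reactants: 8 2,4,5-trihydroxybenzaldehyde
Product: 9 2,5-dihydroxy-4-(methoxymethoxy)benzaldehyde
Conditions: MOMCl (1.05 equiv), K2CO3 (1.1 equiv), acetone, 0 °C → rt, Ar
Reagents that add atoms: chloromethyl methyl ether (MOMCl), COCCl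
Why: Regioselective Williamson-type O-alkylation; the 4-hydroxyl (para to the formyl group, hydrogen-bonded by the 5-hydroxyl) is the most acidic phenol and is the one deprotonated by one equivalent of base, while the 2-hydroxyl is held in the chelate with the aldehyde, as in the selective 4-O-alkylation of 3,4- and 2,4-dihydroxybenzaldehydes.

Step 4
Reactants: 9 2,5-dihydroxy-4-(methoxymethoxy)benzaldehyde
Product: 10 4-(methoxymethoxy)-2,5-bis(triisopropylsilyloxy)benzaldehyde
Conditions: TIPSCl, imidazole, DMF, rt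
Reagents that add atoms: triisopropylsilyl chloride (TIPSCl), CC(C)[Si](Cl)(C(C)C)C(C)C
Why: Standard imidazole-mediated silylation of phenols; the bulky triisopropylsilyl group is chosen because it should resist transfer from the ortho phenol oxygen to the benzylic alkoxide formed in step 5.

Step 5
Reactants: 7 2-methoxy-1-[3-methoxy-4-(3-methylbut-2-enyloxy)phenyl]ethan-1-one; 10 4-(methoxymethoxy)-2,5-bis(triisopropylsilyloxy)benzaldehyde
Product: 12 3-hydroxy-2-methoxy-3-[4-(methoxymethoxy)-2,5-bis(triisopropylsilyloxy)phenyl]-1-[3-methoxy-4-(3-methylbut-2-enyloxy)phenyl]propan-1-one (mixture of racemic diastereomers), via lithium enolate 11 (not isolated)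
Conditions: LDA, THF, −78 °C; then 10, −78 °C; AcOH quench at −78 °C
Reagents that add atoms: none
Why: Directed aldol addition of the chelated Z lithium enolate to a non-enolisable aldehyde; the two new stereocentres form without control, which does not matter because both are erased in steps 6 and 8, and the cold acidic quench limits retro-aldol reaction and silyl migration.

Step 6
Reactants: 12 3-hydroxy-2-methoxy-3-[4-(methoxymethoxy)-2,5-bis(triisopropylsilyloxy)phenyl]-1-[3-methoxy-4-(3-methylbut-2-enyloxy)phenyl]propan-1-one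
Product: 13 2-methoxy-1-[4-(methoxymethoxy)-2,5-bis(triisopropylsilyloxy)phenyl]-3-[3-methoxy-4-(3-methylbut-2-enyloxy)phenyl]propane-1,3-dione
Conditions: Dess–Martin periodinane, NaHCO3, CH2Cl2, 0 °C → rt
Reagents that add atoms: none
Why: Dess–Martin oxidation is the standard non-acidic way from a β-hydroxy ketone to a 1,3-diketone and leaves the alkene, the acetal and the silyl ethers untouched.

Step 7
Reactants: 13 2-methoxy-1-[4-(methoxymethoxy)-2,5-bis(triisopropylsilyloxy)phenyl]-3-[3-methoxy-4-(3-methylbut-2-enyloxy)phenyl]propane-1,3-dione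
Product: 14 1-[2,5-dihydroxy-4-(methoxymethoxy)phenyl]-2-methoxy-3-[3-methoxy-4-(3-methylbut-2-enyloxy)phenyl]propane-1,3-dione
Conditions: TBAF, AcOH, THF (degassed), 0 °C, Ar; used directly
Reagents that add atoms: none
Why: Fluoride cleavage of aryl silyl ethers, buffered with acetic acid so that neither phenoxide-driven retro-Claisen cleavage nor acid-catalysed cyclodehydration of the 2-hydroxyaryl diketone sets in; exclusion of air keeps the hydroquinone from uncontrolled oxidation.

Step 8
Reactants: 14 1-[2,5-dihydroxy-4-(methoxymethoxy)phenyl]-2-methoxy-3-[3-methoxy-4-(3-methylbut-2-enyloxy)phenyl]propane-1,3-dione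
Product: 16 5,8-dihydroxy-3-methoxy-7-(methoxymethoxy)-2-[3-methoxy-4-(3-methylbut-2-enyloxy)phenyl]-4H-chromen-4-one, via acylquinone 15 (not isolated)
Conditions: Ag2O (1.05 equiv), NaHCO3, Na2SO4, CH2Cl2 (0.02 M), dark, 0 °C → rt, Ar
Reagents that add atoms: none
Why: Proposed new method: Ag2O oxidises the 2,5-dihydroxyaryl ring of 14 to acylquinone 15, in which the ring CH next to the acyl group is β to a quinone carbonyl and β to the side-chain ketone and is therefore the most electrophilic carbon; the enol (enolate) oxygen of the 1,3-diketone adds to it, and loss of the proton from that carbon restores the aromatic 5,8-dihydroxy ring. The closest known reaction type is the conjugate addition of heteroatom nucleophiles (alcohols, carboxylates, amines, thiols) to 2-acyl-1,4-benzoquinones made from acylhydroquinones with Ag2O, which has not been shown for a diketone enol oxygen closing a pyranone. The pyranone closes in a 6-endo-trig oxa-Michael mode, forming O1–C8a. No stereocentre is formed. The step needs oxygen to enter at C8a and the ordinary cyclodehydration through the 2-hydroxyl to be shut off: the three-atom tether lets the enol oxygen reach only the ring carbon beside the acyl group, the MOM-oxy group makes the other quinone double bond a deactivated vinylogous ester, and after oxidation the former 2-hydroxyl is a carbonyl oxygen, whose reversible hemiketal formation is unproductive while aromatisation makes the conjugate addition irreversible. Only a slight excess of oxidant is used so that the product, itself a hydroquinone, is not oxidised further.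

Step 9
Reactants: 16 5,8-dihydroxy-3-methoxy-7-(methoxymethoxy)-2-[3-methoxy-4-(3-methylbut-2-enyloxy)phenyl]-4H-chromen-4-one
Product: 17 5-hydroxy-3,8-dimethoxy-7-(methoxymethoxy)-2-[3-methoxy-4-(3-methylbut-2-enyloxy)phenyl]-4H-chromen-4-one
Conditions: MeI (1.2 equiv), K2CO3, acetone (degassed), rt, Ar
Reagents that add atoms: iodomethane, CI
Why: Williamson O-methylation; the 5-hydroxyl is locked in the hydrogen-bonded chelate with the C4 carbonyl and is far less reactive than the free 8-hydroxyl, the usual selectivity of 5,8-dihydroxyflavones.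

Step 10
Reactants: 17 5-hydroxy-3,8-dimethoxy-7-(methoxymethoxy)-2-[3-methoxy-4-(3-methylbut-2-enyloxy)phenyl]-4H-chromen-4-one
Product: 19 5,7-dihydroxy-3,8-dimethoxy-2-[3-methoxy-4-(3-methylbut-2-enyloxy)phenyl]-4H-chromen-4-one (5,7-dihydroxy-3,8,3′-trimethoxy-4′-prenyloxyflavone), via bis-silyl ether 18 (not isolated)
Conditions: TMSOTf, 2,2′-bipyridyl, MeCN, 0 °C → rt; then H2O; aq. NaHCO3 work-up
Reagents that add atoms: none
Why: Silyl triflate/2,2′-bipyridyl cleavage of an aromatic methoxymethyl ether; the aryl oxygen is silylated while bipyridyl takes up the methoxymethyl cation, and water then hydrolyses the silyl ethers, all under buffered aprotic conditions that should not ionise the allylic prenyl ether.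

**Compound list**
1 | 4-bromo-2-methoxyphenol | COc1cc(Br)ccc1O | starting material
2 | prenyl bromide (1-bromo-3-methylbut-2-ene) | CC(C)=CCBr | starting material
3 | 4-bromo-2-methoxy-1-(3-methylbut-2-enyloxy)benzene | COc1cc(Br)ccc1OCC=C(C)C | intermediate
4 | N,2-dimethoxy-N-methylacetamide | COCC(=O)N(C)OC | starting material
5 | [3-methoxy-4-(3-methylbut-2-enyloxy)phenyl]lithium (not isolated) | [Li]c1ccc(OCC=C(C)C)c(OC)c1 | intermediate
6 | lithium 2-methoxy-1-[methoxy(methyl)amino]-1-[3-methoxy-4-(3-methylbut-2-enyloxy)phenyl]ethan-1-olate (racemic, not isolated) | COCC(O[Li])(N(C)OC)c1ccc(OCC=C(C)C)c(OC)c1 | intermediate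
7 | 2-methoxy-1-[3-methoxy-4-(3-methylbut-2-enyloxy)phenyl]ethan-1-one | COCC(=O)c1ccc(OCC=C(C)C)c(OC)c1 | intermediate
8 | 2,4,5-trihydroxybenzaldehyde | O=Cc1cc(O)c(O)cc1O | starting material
9 | 2,5-dihydroxy-4-(methoxymethoxy)benzaldehyde | COCOc1cc(O)c(C=O)cc1O | intermediate
10 | 4-(methoxymethoxy)-2,5-bis(triisopropylsilyloxy)benzaldehyde | COCOc1cc(O[Si](C(C)C)(C(C)C)C(C)C)c(C=O)cc1O[Si](C(C)C)(C(C)C)C(C)C | intermediate
11 | lithium (Z)-2-methoxy-1-[3-methoxy-4-(3-methylbut-2-enyloxy)phenyl]ethen-1-olate (not isolated) | CO/C=C(\O[Li])c1ccc(OCC=C(C)C)c(OC)c1 | intermediate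
12 | 3-hydroxy-2-methoxy-3-[4-(methoxymethoxy)-2,5-bis(triisopropylsilyloxy)phenyl]-1-[3-methoxy-4-(3-methylbut-2-enyloxy)phenyl]propan-1-one (mixture of racemic diastereomers) | COCOc1cc(O[Si](C(C)C)(C(C)C)C(C)C)c(C(O)C(OC)C(=O)c2ccc(OCC=C(C)C)c(OC)c2)cc1O[Si](C(C)C)(C(C)C)C(C)C | intermediate
13 | 2-methoxy-1-[4-(methoxymethoxy)-2,5-bis(triisopropylsilyloxy)phenyl]-3-[3-methoxy-4-(3-methylbut-2-enyloxy)phenyl]propane-1,3-dione | COCOc1cc(O[Si](C(C)C)(C(C)C)C(C)C)c(C(=O)C(OC)C(=O)c2ccc(OCC=C(C)C)c(OC)c2)cc1O[Si](C(C)C)(C(C)C)C(C)C | intermediate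
14 | 1-[2,5-dihydroxy-4-(methoxymethoxy)phenyl]-2-methoxy-3-[3-methoxy-4-(3-methylbut-2-enyloxy)phenyl]propane-1,3-dione | COCOc1cc(O)c(C(=O)C(OC)C(=O)c2ccc(OCC=C(C)C)c(OC)c2)cc1O | intermediate
15 | 2-{2-methoxy-3-[3-methoxy-4-(3-methylbut-2-enyloxy)phenyl]-3-oxopropanoyl}-5-(methoxymethoxy)cyclohexa-2,5-diene-1,4-dione (not isolated) | COCOC1=CC(=O)C(C(=O)C(OC)C(=O)c2ccc(OCC=C(C)C)c(OC)c2)=CC1=O | intermediate
16 | 5,8-dihydroxy-3-methoxy-7-(methoxymethoxy)-2-[3-methoxy-4-(3-methylbut-2-enyloxy)phenyl]-4H-chromen-4-one | COCOc1cc(O)c2c(=O)c(OC)c(-c3ccc(OCC=C(C)C)c(OC)c3)oc2c1O | intermediate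
17 | 5-hydroxy-3,8-dimethoxy-7-(methoxymethoxy)-2-[3-methoxy-4-(3-methylbut-2-enyloxy)phenyl]-4H-chromen-4-one | COCOc1cc(O)c2c(=O)c(OC)c(-c3ccc(OCC=C(C)C)c(OC)c3)oc2c1OC | intermediate
18 | 3,8-dimethoxy-2-[3-methoxy-4-(3-methylbut-2-enyloxy)phenyl]-5,7-bis(trimethylsilyloxy)-4H-chromen-4-one (not isolated) | COc1cc(-c2oc3c(OC)c(O[Si](C)(C)C)cc(O[Si](C)(C)C)c3c(=O)c2OC)ccc1OCC=C(C)C | intermediate
19 | 5,7-dihydroxy-3,8-dimethoxy-2-[3-methoxy-4-(3-methylbut-2-enyloxy)phenyl]-4H-chromen-4-one (5,7-dihydroxy-3,8,3′-trimethoxy-4′-prenyloxyflavone) | COc1cc(-c2oc3c(OC)c(O)cc(O)c3c(=O)c2OC)ccc1OCC=C(C)C | target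

**Step count**
Total: 10 steps. Longest linear sequence: 8 steps (steps 3–10 from 8, or steps 1, 2 and 5–10 from 1).

**Steps most likely to fail**

1. Step 8 (proposed new method). The acylquinone may be consumed by intermolecular addition or decomposition faster than the ring closes. The diketone enolate may be oxidised by the quinone through single-electron transfer. The α-methoxy diketone may enolise too slowly. The product hydroquinone may be oxidised further; a dithionite wash should reverse that.
Fallback (known chemistry, sets out from ketone 7, returns at 16): the C8 oxygen is introduced after ring closure by Elbs persulfate oxidation instead of being created in the closure. Commercial 2,4,6-trihydroxybenzaldehyde is persilylated (TBSCl, imidazole, DMF) to 2,4,6-tris(tert-butyldimethylsilyloxy)benzaldehyde F1. Aldol addition of the lithium enolate 11 of ketone 7 gives 3-hydroxy-2-methoxy-1-[3-methoxy-4-(3-methylbut-2-enyloxy)phenyl]-3-[2,4,6-tris(tert-butyldimethylsilyloxy)phenyl]propan-1-one F2, and Dess–Martin oxidation gives the corresponding propane-1,3-dione F3. Buffered TBAF frees 2-methoxy-1-[3-methoxy-4-(3-methylbut-2-enyloxy)phenyl]-3-(2,4,6-trihydroxyphenyl)propane-1,3-dione F4. Its two ortho hydroxyls are equivalent, so cyclodehydration in NaOAc-buffered acetic acid at 80 °C can give only 5,7-dihydroxy-3-methoxy-2-[3-methoxy-4-(3-methylbut-2-enyloxy)phenyl]-4H-chromen-4-one F5. The acidic 7-hydroxyl is protected selectively (MOMCl, i-Pr2NEt) to give 5-hydroxy-3-methoxy-7-(methoxymethoxy)-2-[3-methoxy-4-(3-methylbut-2-enyloxy)phenyl]-4H-chromen-4-one F6. Elbs oxidation (K2S2O8, aq. KOH–pyridine, 0 °C → rt) places a sulfate para to the 5-hydroxyl, at C8, giving potassium 5-hydroxy-3-methoxy-7-(methoxymethoxy)-2-[3-methoxy-4-(3-methylbut-2-enyloxy)phenyl]-4-oxo-4H-chromen-8-yl sulfate F7. Mild solvolytic desulfation (wet THF, trace acid, rt) then gives 16.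

2. Step 5. The aldol addition to the hindered, electron-rich aldehyde may revert, and the ortho silyl group may move from the phenol oxygen to the new benzylic alkoxide.
Fallback (sets out from aldehyde 10, returns at diketone 13): the diketone is made by C-acylation, so no benzylic alkoxide is formed and step 6 is not needed. Pinnick oxidation of 10 (NaClO2, NaH2PO4, 2-methyl-2-butene, t-BuOH–H2O) gives 4-(methoxymethoxy)-2,5-bis(triisopropylsilyloxy)benzoic acid F8. Coupling with 1H-benzotriazole (EDC, CH2Cl2) gives 1-[4-(methoxymethoxy)-2,5-bis(triisopropylsilyloxy)benzoyl]-1H-benzotriazole F9. Acylation of two equivalents of lithium enolate 11 (from 7, LDA, THF, −78 → 0 °C) with this N-acylbenzotriazole gives 13.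

3. Step 10. The silyl triflate may ionise the allylic aryl prenyl ether, so that the prenyl group is lost together with the acetal.
Fallback (sets out from 17, returns at 19): both acid-labile groups are removed on purpose and the prenyl ether is put back. HCl in MeOH at 60 °C cleaves the acetal and the prenyl ether to give 5,7-dihydroxy-2-(4-hydroxy-3-methoxyphenyl)-3,8-dimethoxy-4H-chromen-4-one F10. The most acidic, non-chelated 7-hydroxyl is acylated with one equivalent of pivaloyl chloride (Et3N, CH2Cl2, 0 °C) to give 5-hydroxy-2-(4-hydroxy-3-methoxyphenyl)-3,8-dimethoxy-4-oxo-4H-chromen-7-yl pivalate F11. Mitsunobu etherification of the 4′-hydroxyl with 3-methylbut-2-en-1-ol (PPh3, DIAD, THF; the chelated 5-hydroxyl does not react) gives 5-hydroxy-3,8-dimethoxy-2-[3-methoxy-4-(3-methylbut-2-enyloxy)phenyl]-4-oxo-4H-chromen-7-yl pivalate F12. K2CO3 in MeOH at rt then removes the pivalate to give 19.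

**Further compounds**
F1 | step 8 | 2,4,6-tris(tert-butyldimethylsilyloxy)benzaldehyde | O=Cc1c(O[Si](C)(C)C(C)(C)C)cc(O[Si](C)(C)C(C)(C)C)cc1O[Si](C)(C)C(C)(C)C
F2 | step 8 | 3-hydroxy-2-methoxy-1-[3-methoxy-4-(3-methylbut-2-enyloxy)phenyl]-3-[2,4,6-tris(tert-butyldimethylsilyloxy)phenyl]propan-1-one | COC(C(O)c1c(O[Si](C)(C)C(C)(C)C)cc(O[Si](C)(C)C(C)(C)C)cc1O[Si](C)(C)C(C)(C)C)C(=O)c1ccc(OCC=C(C)C)c(OC)c1
F3 | step 8 | 2-methoxy-1-[3-methoxy-4-(3-methylbut-2-enyloxy)phenyl]-3-[2,4,6-tris(tert-butyldimethylsilyloxy)phenyl]propane-1,3-dione | COC(C(=O)c1c(O[Si](C)(C)C(C)(C)C)cc(O[Si](C)(C)C(C)(C)C)cc1O[Si](C)(C)C(C)(C)C)C(=O)c1ccc(OCC=C(C)C)c(OC)c1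
F4 | step 8 | 2-methoxy-1-[3-methoxy-4-(3-methylbut-2-enyloxy)phenyl]-3-(2,4,6-trihydroxyphenyl)propane-1,3-dione | COC(C(=O)c1c(O)cc(O)cc1O)C(=O)c1ccc(OCC=C(C)C)c(OC)c1
F5 | step 8 | 5,7-dihydroxy-3-methoxy-2-[3-methoxy-4-(3-methylbut-2-enyloxy)phenyl]-4H-chromen-4-one | COc1cc(-c2oc3cc(O)cc(O)c3c(=O)c2OC)ccc1OCC=C(C)C
F6 | step 8 | 5-hydroxy-3-methoxy-7-(methoxymethoxy)-2-[3-methoxy-4-(3-methylbut-2-enyloxy)phenyl]-4H-chromen-4-one | COc1cc(-c2oc3cc(OCOC)cc(O)c3c(=O)c2OC)ccc1OCC=C(C)C
F7 | step 8 | potassium 5-hydroxy-3-methoxy-7-(methoxymethoxy)-2-[3-methoxy-4-(3-methylbut-2-enyloxy)phenyl]-4-oxo-4H-chromen-8-yl sulfate | COc1cc(-c2oc3c(OS(=O)(=O)[O-])c(OCOC)cc(O)c3c(=O)c2OC)ccc1OCC=C(C)C.[K+]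
F8 | step 5 | 4-(methoxymethoxy)-2,5-bis(triisopropylsilyloxy)benzoic acid | COCOc1cc(O[Si](C(C)C)(C(C)C)C(C)C)c(C(=O)O)cc1O[Si](C(C)C)(C(C)C)C(C)C
F9 | step 5 | 1-[4-(methoxymethoxy)-2,5-bis(triisopropylsilyloxy)benzoyl]-1H-benzotriazole | COCOc1cc(O[Si](C(C)C)(C(C)C)C(C)C)c(C(=O)n2nnc3ccccc32)cc1O[Si](C(C)C)(C(C)C)C(C)C
F10 | step 10 | 5,7-dihydroxy-2-(4-hydroxy-3-methoxyphenyl)-3,8-dimethoxy-4H-chromen-4-one | COc1cc(-c2oc3c(OC)c(O)cc(O)c3c(=O)c2OC)ccc1O
F11 | step 10 | 5-hydroxy-2-(4-hydroxy-3-methoxyphenyl)-3,8-dimethoxy-4-oxo-4H-chromen-7-yl pivalate | COc1cc(-c2oc3c(OC)c(OC(=O)C(C)(C)C)cc(O)c3c(=O)c2OC)ccc1O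
F12 | step 10 | 5-hydroxy-3,8-dimethoxy-2-[3-methoxy-4-(3-methylbut-2-enyloxy)phenyl]-4-oxo-4H-chromen-7-yl pivalate | COc1cc(-c2oc3c(OC)c(OC(=O)C(C)(C)C)cc(O)c3c(=O)c2OC)ccc1OCC=C(C)C
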